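**Retrosynthetic overview**
1. Target 22 ⇒ γ-lactone 19 carrying cis ArCH(OH) and CH2OSi arms; the tetrahydrofuran ring (C6–O7–C8) is closed last by quinone-methide cyclisation, which also sets C8.
2. 19 ⇒ lactone 14 + O-TBS-vanillin 15: C1–C8 by lactone aldol, then C1 inverted by enolate protonation.
3. 14 ⇒ ester-aldehyde 9 + aryl Grignard from 11: the γ-lactone ring (O3–C4) is formed first.
4. 9 ⇒ ester 7 ⇒ allylic alcohol 3: the central C1–C5 bond and the C5 centre come from a Johnson–Claisen [3,3] rearrangement with chirality transfer from (S)-but-3-en-2-ol, the only chiral material bought.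
5. Ring order: γ-lactone (step 5), then tetrahydrofuran (step 8).

Assumption: C1–C8 are the target's 3,7-dioxabicyclo[3.3.0]octan-2-one locants (C2 lactone C=O, C4 syringyl carbon, C1/C5 ring-fusion carbons, C6 CH2, C8 guaiacyl carbon; target = 1S,4S,5R,8S, both aryls exo); 1, 2, 4, 10 and 15 are taken as catalogue compounds.

**Step 1**
Reactants: 1 (S)-but-3-en-2-ol; 2 allyloxy(tert-butyl)dimethylsilane
Product: 3 (2S,3E)-5-[(tert-butyldimethylsilyl)oxy]pent-3-en-2-ol
Conditions: Grubbs II (3 mol%), 2 (3 equiv), CH2Cl2, 40 °C; chromatography to remove the Z isomer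
Reagents that add atoms: none
Why: Olefin cross-metathesis of a secondary allylic alcohol with an allyl ether favours the E cross-product and leaves the purchased carbinol centre untouched.

**Step 2**
Reactants: 3 (2S,3E)-5-[(tert-butyldimethylsilyl)oxy]pent-3-en-2-ol; 4 triethyl orthoacetate
Product: 7 ethyl (3S,4E)-3-{[(tert-butyldimethylsilyl)oxy]methyl}hex-4-enoate, via mixed orthoester 5 (not isolated), via ketene acetal 6 (not isolated)
Conditions: 4 (6 equiv), EtCO2H (0.1 equiv), 138 °C, EtOH distilled off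
Reagents that add atoms: none
Why: The Johnson–Claisen [3,3]-sigmatropic rearrangement runs through a chair transition state with the methyl group equatorial, so it forms the C1–C5 bond and transfers the (S)-carbinol chirality to C5 (3S in 7).

**Step 3**
Reactants: 7 ethyl (3S,4E)-3-{[(tert-butyldimethylsilyl)oxy]methyl}hex-4-enoate
Product: 9 ethyl (3R)-3-{[(tert-butyldimethylsilyl)oxy]methyl}-4-oxobutanoate, via ozonide 8 (not isolated)
Conditions: O3, CH2Cl2, −78 °C; PPh3, −78 °C → rt; used crude at once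
Reagents that add atoms: ozone, [O-][O+]=O
Why: Ozonolysis with reductive work-up cleaves the propenyl group to the C4 aldehyde without touching C5, whose descriptor changes only by CIP priority.

**Step 4**
Reactants: 10 4-bromo-2,6-dimethoxyphenol
Product: 11 (4-bromo-2,6-dimethoxyphenoxy)(tert-butyl)dimethylsilane
Conditions: TBSCl, imidazole, DMF, rt
Reagents that add atoms: tert-butyldimethylsilyl chloride, CC(C)(C)[Si](C)(C)Cl
Why: Silyl ether formation masks the acidic phenol so that the aryl Grignard reagent can be made; no stereocentre is involved.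

**Step 5**
Reactants: 9 ethyl (3R)-3-{[(tert-butyldimethylsilyl)oxy]methyl}-4-oxobutanoate; 11 (4-bromo-2,6-dimethoxyphenoxy)(tert-butyl)dimethylsilane
Product: 14 (4R,5S)-4-{[(tert-butyldimethylsilyl)oxy]methyl}-5-{4-[(tert-butyldimethylsilyl)oxy]-3,5-dimethoxyphenyl}dihydrofuran-2(3H)-one, via aryl Grignard reagent 12 (not isolated), via magnesium alkoxide 13 (not isolated)
Conditions: 11, Mg, THF, 50 °C; then 9, THF, −78 °C → rt; aq NH4Cl; chromatography
Reagents that add atoms: none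
Why: Grignard addition is chemoselective for the aldehyde, and Felkin–Anh control (aryl anti to the bulkier CH2OTBS arm, expected to be modest) sets C4 as S before the alkoxide closes onto the ester to give the 4,5-trans γ-lactone, the minor cis isomer being removed.

**Step 6**
Reactants: 14 (4R,5S)-4-{[(tert-butyldimethylsilyl)oxy]methyl}-5-{4-[(tert-butyldimethylsilyl)oxy]-3,5-dimethoxyphenyl}dihydrofuran-2(3H)-one; 15 4-[(tert-butyldimethylsilyl)oxy]-3-methoxybenzaldehyde
Product: 17 (3R,4R,5S)-3-[{4-[(tert-butyldimethylsilyl)oxy]-3-methoxyphenyl}(hydroxy)methyl]-4-{[(tert-butyldimethylsilyl)oxy]methyl}-5-{4-[(tert-butyldimethylsilyl)oxy]-3,5-dimethoxyphenyl}dihydrofuran-2(3H)-one (both carbinol epimers), via lithium enolate 16 (not isolated)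
Conditions: LDA (1.1 equiv), THF, −78 °C; 15, −78 °C, 30 min; AcOH, −78 °C
Reagents that add atoms: none
Why: In this lactone enolate aldol addition the aldehyde enters anti to the neighbouring CH2OTBS group, forming the C1–C8 bond as the 3,4-trans adduct, while the carbinol carbon (C8) is left as an epimer mixture that converges in step 8.

**Step 7**
Reactants: 17 (3R,4R,5S)-aldol adduct
Product: 19 (3S,4R,5S)-3-[{4-[(tert-butyldimethylsilyl)oxy]-3-methoxyphenyl}(hydroxy)methyl]-4-{[(tert-butyldimethylsilyl)oxy]methyl}-5-{4-[(tert-butyldimethylsilyl)oxy]-3,5-dimethoxyphenyl}dihydrofuran-2(3H)-one (both carbinol epimers), via dilithium alkoxide enolate 18 (not isolated)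
Conditions: LDA (2.5 equiv), THF, −78 → −40 °C; AcOH in THF, −78 °C; chromatography
Reagents that add atoms: none
Why: Deprotonation gives the alkoxide–enolate dianion, which resists β-elimination, and kinetic protonation anti to the CH2OTBS group inverts lactone C3 (= C1) to S, giving the 3,4-cis arrangement needed for ring closure.

**Step 8**
Reactants: 19 (3S,4R,5S)-aldol adduct
Product: 22 (1S,4S,5R,8S)-4-(4-hydroxy-3,5-dimethoxyphenyl)-8-(4-hydroxy-3-methoxyphenyl)-3,7-dioxabicyclo[3.3.0]octan-2-one, via desilylated lactone 20 (not isolated), via quinone methide 21 (not isolated)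
Conditions: TBAF, AcOH (3.3 equiv each), THF, 0 °C → rt; then TsOH·H2O (10 mol%), CH2Cl2, 0 °C → rt
Reagents that add atoms: none
Why: Buffered fluoride desilylation followed by acid ionises the p-hydroxybenzylic C8–OH to a quinone methide that the cis CH2OH traps 5-exo (intramolecular oxa-1,6-addition), giving the cis-fused tetrahydrofuran with the aryl on the convex face, so both carbinol epimers converge on 8S.

**Compound list**
1 | (S)-but-3-en-2-ol | C[C@H](O)C=C | starting material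
2 | allyloxy(tert-butyl)dimethylsilane | C=CCO[Si](C)(C)C(C)(C)C | starting material
3 | (2S,3E)-5-[(tert-butyldimethylsilyl)oxy]pent-3-en-2-ol | C[C@H](O)/C=C/CO[Si](C)(C)C(C)(C)C | intermediate
4 | triethyl orthoacetate | CC(OCC)(OCC)OCC | starting material
5 | mixed orthoester, tert-butyl{[(2E,4S)-4-(1,1-diethoxyethoxy)pent-2-en-1-yl]oxy}dimethylsilane | C[C@H](OC(C)(OCC)OCC)/C=C/CO[Si](C)(C)C(C)(C)C | intermediate
6 | ketene acetal, tert-butyl({(2E,4S)-4-[(1-ethoxyethenyl)oxy]pent-2-en-1-yl}oxy)dimethylsilane | C[C@H](OC(=C)OCC)/C=C/CO[Si](C)(C)C(C)(C)C | intermediate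
7 | ethyl (3S,4E)-3-{[(tert-butyldimethylsilyl)oxy]methyl}hex-4-enoate | CCOC(=O)C[C@H](CO[Si](C)(C)C(C)(C)C)/C=C/C | intermediate
8 | ozonide, ethyl (3R)-4-[(tert-butyldimethylsilyl)oxy]-3-(5-methyl-1,2,4-trioxolan-3-yl)butanoate (trioxolane carbons unassigned) | CCOC(=O)C[C@H](CO[Si](C)(C)C(C)(C)C)C1OOC(C)O1 | intermediate
9 | ethyl (3R)-3-{[(tert-butyldimethylsilyl)oxy]methyl}-4-oxobutanoate | CCOC(=O)C[C@H](CO[Si](C)(C)C(C)(C)C)C=O | intermediate
10 | 4-bromo-2,6-dimethoxyphenol | COc1cc(Br)cc(OC)c1O | starting material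
11 | (4-bromo-2,6-dimethoxyphenoxy)(tert-butyl)dimethylsilane | COc1cc(Br)cc(OC)c1O[Si](C)(C)C(C)(C)C | intermediate
12 | {4-[(tert-butyldimethylsilyl)oxy]-3,5-dimethoxyphenyl}magnesium bromide | COc1cc([Mg]Br)cc(OC)c1O[Si](C)(C)C(C)(C)C | intermediate
13 | bromomagnesium alkoxide of ethyl (3R,4S)-3-{[(tert-butyldimethylsilyl)oxy]methyl}-4-{4-[(tert-butyldimethylsilyl)oxy]-3,5-dimethoxyphenyl}-4-hydroxybutanoate | CCOC(=O)C[C@H](CO[Si](C)(C)C(C)(C)C)[C@H](O[Mg]Br)c1cc(OC)c(O[Si](C)(C)C(C)(C)C)c(OC)c1 | intermediate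
14 | (4R,5S)-4-{[(tert-butyldimethylsilyl)oxy]methyl}-5-{4-[(tert-butyldimethylsilyl)oxy]-3,5-dimethoxyphenyl}dihydrofuran-2(3H)-one | O=C1C[C@H](CO[Si](C)(C)C(C)(C)C)[C@@H](c2cc(OC)c(O[Si](C)(C)C(C)(C)C)c(OC)c2)O1 | intermediate
15 | 4-[(tert-butyldimethylsilyl)oxy]-3-methoxybenzaldehyde | COc1cc(C=O)ccc1O[Si](C)(C)C(C)(C)C | starting material
16 | lithium enolate of 14 (4R,5S) | [Li]OC1=C[C@H](CO[Si](C)(C)C(C)(C)C)[C@@H](c2cc(OC)c(O[Si](C)(C)C(C)(C)C)c(OC)c2)O1 | intermediate
17 | (3R,4R,5S)-3-[{4-[(tert-butyldimethylsilyl)oxy]-3-methoxyphenyl}(hydroxy)methyl]-4-{[(tert-butyldimethylsilyl)oxy]methyl}-5-{4-[(tert-butyldimethylsilyl)oxy]-3,5-dimethoxyphenyl}dihydrofuran-2(3H)-one, carbinol epimers | O=C1[C@@H](C(O)c2ccc(O[Si](C)(C)C(C)(C)C)c(OC)c2)[C@H](CO[Si](C)(C)C(C)(C)C)[C@@H](c2cc(OC)c(O[Si](C)(C)C(C)(C)C)c(OC)c2)O1 | intermediate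
18 | dilithium alkoxide enolate of 17 (4R,5S) | [Li]OC1=C(C(O[Li])c2ccc(O[Si](C)(C)C(C)(C)C)c(OC)c2)[C@H](CO[Si](C)(C)C(C)(C)C)[C@@H](c2cc(OC)c(O[Si](C)(C)C(C)(C)C)c(OC)c2)O1 | intermediate
19 | (3S,4R,5S)-epimer of 17 (3,4-cis), carbinol epimers | O=C1[C@H](C(O)c2ccc(O[Si](C)(C)C(C)(C)C)c(OC)c2)[C@H](CO[Si](C)(C)C(C)(C)C)[C@@H](c2cc(OC)c(O[Si](C)(C)C(C)(C)C)c(OC)c2)O1 | intermediate
20 | (3S,4R,5S)-3-[hydroxy(4-hydroxy-3-methoxyphenyl)methyl]-5-(4-hydroxy-3,5-dimethoxyphenyl)-4-(hydroxymethyl)dihydrofuran-2(3H)-one, carbinol epimers | O=C1[C@H](C(O)c2ccc(O)c(OC)c2)[C@H](CO)[C@@H](c2cc(OC)c(O)c(OC)c2)O1 | intermediate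
21 | p-quinone methide of 20: (4R,5S)-5-(4-hydroxy-3,5-dimethoxyphenyl)-4-(hydroxymethyl)-3-[(3-methoxy-4-oxocyclohexa-2,5-dien-1-ylidene)methyl]dihydrofuran-2(3H)-one, C3 arranged as in 20, exocyclic alkene geometry unassigned | COC1=CC(=C[C@H]2C(=O)O[C@H](c3cc(OC)c(O)c(OC)c3)[C@H]2CO)C=CC1=O | intermediate
22 | (1S,4S,5R,8S)-4-(4-hydroxy-3,5-dimethoxyphenyl)-8-(4-hydroxy-3-methoxyphenyl)-3,7-dioxabicyclo[3.3.0]octan-2-one | COc1cc([C@H]2OC[C@H]3[C@@H]2C(=O)O[C@@H]3c2cc(OC)c(O)c(OC)c2)ccc1O | target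

**Totals**
Total step count: 8. Longest linear sequence: 7 (steps 1, 2, 3, 5, 6, 7, 8); step 4 is a one-step side branch.

**Steps most likely to fail**

Step 5 is the weakest for selectivity: the two arms on C5 (CH2OTBS and CH2CO2Et) are similar in size, so open-chain Felkin control at C4 may give a poor trans:cis ratio, and the aldehyde can epimerise. The fallback sets out from 7 and comes back at 14, and sets C4 inside a ring instead. Saponification of 7 (LiOH, THF–H2O) gives (3S,4E)-3-{[(tert-butyldimethylsilyl)oxy]methyl}hex-4-enoic acid F1. Ozonolysis (O3, then PPh3) gives directly the cyclic pseudo-acid (4R)-4-{[(tert-butyldimethylsilyl)oxy]methyl}-5-hydroxydihydrofuran-2(3H)-one F2 as an anomer mixture. BF3·OEt2 with 2,6-dimethoxyphenol (CH2Cl2, −40 °C) then arylates the cyclic acyl-oxocarbenium ion para to the phenol OH and anti to the neighbouring CH2OTBS group, giving (4R,5S)-4-{[(tert-butyldimethylsilyl)oxy]methyl}-5-(4-hydroxy-3,5-dimethoxyphenyl)dihydrofuran-2(3H)-one F3. TBSCl/imidazole returns 14.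

Step 7 may fail through retro-aldol of the aldolate before the second deprotonation, or through poor facial selectivity in the protonation.

Step 8 may fail because the free phenoxide/phenol next to a β-hydroxy lactone can undergo retro-aldol or translactonisation before the ring closes, and prolonged acid can erode the exo selectivity at C8. The fallback sets out from 19 and comes back at 22, closing the ring before the phenols are unmasked. BF3·OEt2 (CH2Cl2, −78 → −40 °C) ionises the benzylic C8–OH of 19 while the phenols are still silylated; the cation is captured by the oxygen of the neighbouring CH2OTBS group, which loses its silyl group, to give (1S,4S,5R,8S)-4-{4-[(tert-butyldimethylsilyl)oxy]-3,5-dimethoxyphenyl}-8-{4-[(tert-butyldimethylsilyl)oxy]-3-methoxyphenyl}-3,7-dioxabicyclo[3.3.0]octan-2-one F4. TBAF/AcOH then frees the two phenols to give 22.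

**Further compounds**
F1 | step 5 | (3S,4E)-3-{[(tert-butyldimethylsilyl)oxy]methyl}hex-4-enoic acid | OC(=O)C[C@H](CO[Si](C)(C)C(C)(C)C)/C=C/C
F2 | step 5 | (4R)-4-{[(tert-butyldimethylsilyl)oxy]methyl}-5-hydroxydihydrofuran-2(3H)-one (anomer mixture) | O=C1C[C@H](CO[Si](C)(C)C(C)(C)C)C(O)O1
F3 | step 5 | (4R,5S)-4-{[(tert-butyldimethylsilyl)oxy]methyl}-5-(4-hydroxy-3,5-dimethoxyphenyl)dihydrofuran-2(3H)-one | O=C1C[C@H](CO[Si](C)(C)C(C)(C)C)[C@@H](c2cc(OC)c(O)c(OC)c2)O1
F4 | step 8 | (1S,4S,5R,8S)-4-{4-[(tert-butyldimethylsilyl)oxy]-3,5-dimethoxyphenyl}-8-{4-[(tert-butyldimethylsilyl)oxy]-3-methoxyphenyl}-3,7-dioxabicyclo[3.3.0]octan-2-one | COc1cc([C@H]2OC[C@H]3[C@@H]2C(=O)O[C@@H]3c2cc(OC)c(O[Si](C)(C)C(C)(C)C)c(OC)c2)ccc1O[Si](C)(C)C(C)(C)C
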